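**Retrosynthetic overview**

1. Numbering: ring B = C1(=O)–C2(side chain)–C3(H)–C4(=O)–C4a–C8a; ring A = C4a–C5(OH)–C6–C7–C8(OH)–C8a; the carbinol carbon is C1'. The last disconnection is the C1'–O acyl bond (Steglich), giving the (R)-alcohol 15 and 3,4-dimethylpent-3-enoic acid.
2. Key disconnection: C2–C3 and C1–C8a are cut together. This is an inverse-demand [4+2] between 2-(1-acetoxyvinyl)-1,4-benzoquinone (C3=C4–C4a=C8a) and a chiral triisopropylsilyl ynol ether (C1≡C2 carrying C1').
3. Enabling feature: ring A is a hydroquinone. At the p-quinone level its C4a–C8a bond is no longer aromatic but an electron-poor alkene conjugated to C8=O. This makes C3, by nature the enolate carbon of the C4 ketone, the electrophilic end of a diene. It can then join C2, the enolate-type carbon of a masked ketene: two carbons of like polarity united by polarity reversal.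
4. 5,8-Dihydroxy-1,4-naphthoquinones are tautomerically degenerate, so it does not matter that ring A leaves the sequence as the quinone and ring B as the diol. Ring order: ring A is bought as an arene, ring B is formed in the key step.
5. Ynol ether: methyl (R)-glycidate (source of C1'), alkenyl-copper epoxide opening, silyl ether, Kowalski homologation. Diene: 2',5'-dimethoxyacetophenone, enol acetate, oxidative demethylation.

Key step: step 6

Remark on the chemistry (assumption): the two proton-transfer tautomers of a 5,8-dihydroxy-1,4-naphthoquinone interconvert fast. The 6-substituted form released in step 9 and the 2-substituted form drawn for 15 and for the target are therefore one compound.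

**Step 1**
Reactants: 1 methyl (R)-oxirane-2-carboxylate; 2 2-methylprop-1-enylmagnesium bromide
Product: 3 methyl (R)-2-hydroxy-5-methylhex-4-enoate
Conditions: CuBr·SMe2 (10 mol %), THF, −40 °C; aq. NH4Cl
Reagents that add atoms: none
Why: Copper-catalysed SN2 opening of a terminal epoxide by an alkenyl Grignard reagent should occur at the unsubstituted C3 of the glycidate, so the C2–O stereocentre of the chiral-pool epoxide is not touched and becomes C1' with (R) configuration.

**Step 2**
Reactants: 3 methyl (R)-2-hydroxy-5-methylhex-4-enoate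
Product: 4 methyl (R)-2-(tert-butyldimethylsilyloxy)-5-methylhex-4-enoate
Conditions: TBSCl, imidazole, DMF, 25 °C
Reagents that add atoms: tert-butyldimethylsilyl chloride, CC(C)(C)[Si](C)(C)Cl
Why: Standard imidazole-promoted O-silylation of a secondary alcohol gives an ether that is a poor leaving group and survives organolithium reagents, and it does not involve the stereocentre.

**Step 3**
Reactants: 4 methyl (R)-2-(tert-butyldimethylsilyloxy)-5-methylhex-4-enoate
Product: 7 (R)-3-(tert-butyldimethylsilyloxy)-6-methyl-1-(triisopropylsilyloxy)hept-5-en-1-yne, via dibromoketone lithium enolate 5 (not isolated), via lithium ynolate 6 (not isolated)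
Conditions: CH2Br2, lithium 2,2,6,6-tetramethylpiperidide (LiTMP), THF, −78 °C, then 4; n-BuLi, −78 to 0 °C; i-Pr3SiOTf, −78 to 0 °C
Reagents that add atoms: dibromomethane, BrCBr; triisopropylsilyl trifluoromethanesulfonate, CC(C)[Si](OS(=O)(=O)C(F)(F)F)(C(C)C)C(C)C
Why: In the Kowalski ester homologation, LiCHBr2 adds to the ester, bromine–lithium exchange on enolate 5 triggers a 1,2-shift of the carbinol carbon with retention (as shown for alpha-chiral esters), and the bulky silyl triflate traps ynolate 6 on oxygen.

**Step 4**
Reactants: 8 2',5'-dimethoxyacetophenone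
Product: 9 1-(2,5-dimethoxyphenyl)vinyl acetate
Conditions: isopropenyl acetate (solvent), p-TsOH·H2O (cat.), reflux, acetone distilled off
Reagents that add atoms: isopropenyl acetate, CC(=C)OC(C)=O
Why: Acid-catalysed enol-ester exchange with isopropenyl acetate is driven by loss of acetone, and the ketone has only one enolisable position, so a single enol acetate can form.

**Step 5**
Reactants: 9 1-(2,5-dimethoxyphenyl)vinyl acetate
Product: 10 2-(1-acetoxyvinyl)-1,4-benzoquinone
Conditions: (NH4)2Ce(NO3)6 (2.2 equiv), MeCN–H2O, 0 °C, 10 min; cold extractive work-up, used at once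
Reagents that add atoms: water, O
Why: Oxidative demethylation of a 1,4-dimethoxyarene to the quinone, as used to make other vinylquinones, starts at the arene as the most easily oxidised site, and the enol acetate should survive the short cold contact with aqueous acid.

**Step 6**
Reactants: 7 (R)-3-(tert-butyldimethylsilyloxy)-6-methyl-1-(triisopropylsilyloxy)hept-5-en-1-yne; 10 2-(1-acetoxyvinyl)-1,4-benzoquinone
Product: 12 5,8-dihydroxy-3-[(R)-1-(tert-butyldimethylsilyloxy)-4-methylpent-3-enyl]-4-(triisopropylsilyloxy)naphthalen-1-yl acetate (target numbering: C1–OTIPS and C2–side chain and C4–OAc), via enedione cycloadduct 11 (not isolated)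
Conditions: PhMe, 4 Å MS, dark, argon, 10 (1.3 equiv) added over 2 h at 25 °C, then 45 °C
Reagents that add atoms: none
Why: Proposed new method: with ring A at the p-benzoquinone level the C4a–C8a bond of 10 is a true electron-poor alkene which, together with the 1-acetoxyvinyl group, makes up an s-cis diene (C3=C4–C4a=C8a) that carries the C8 carbonyl on its ring terminus, and the electron-rich ynol ether 7 should add to it in a thermally allowed, concerted but asynchronous inverse-electron-demand [4+2] cycloaddition in which its nucleophilic carbon (C2) leads by bonding to the vinylogous acceptor carbon C3 and the silyloxy-bearing carbon (C1) follows at C8a. The closest known reaction types are the vinylquinone Diels–Alder reaction, in which 2-vinyl-1,4-benzoquinones serve as dienes toward enol ethers, styrenes and other electron-rich alkenes, and the inverse-demand cycloadditions of siloxyalkynes, alkoxyalkynes and ynamines to 2-pyranones and 1,2-diazines; an ynol ether has not been shown as the partner of a vinylquinone. Ring B, the only ring closed, forms as a six-membered carbocycle in the suprafacial [4+2] mode, and enedione 11 then aromatises both rings by two proton shifts (C8a–H and one C3–H to the oxygens at C8 and C5), which makes the step irreversible and delivers all four oxygens of the naphthazarin in differentiated form. The only new stereocentre, C8a of 11, is erased in this tautomerisation, whereas C1' is a propargylic spectator that is never alpha to a carbonyl group and should keep its (R) configuration. The step needs orientational selectivity and site selectivity for the diene over the C6=C7 alkene of 10 and over the trisubstituted alkene of 7: a perturbation picture of the 2-vinylquinone LUMO puts the largest terminal coefficient on the exocyclic CH2 and a near-node on the acetoxy-bearing carbon, this CH2 is the only unhindered acceptor site for an alkyne that is branched at both ends, addition to C6=C7 could only be a stepwise [2+2] through a zwitterion that toluene disfavours, and the side-chain alkene is far less nucleophilic than the ynol ether. Slow addition of 10 keeps its concentration low and so holds back its second-order self-dimerisation.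

**Step 7**
Reactants: 12 5,8-dihydroxy-3-[(R)-1-(tert-butyldimethylsilyloxy)-4-methylpent-3-enyl]-4-(triisopropylsilyloxy)naphthalen-1-yl acetate
Product: 13 5-acetoxy-7-[(R)-1-(tert-butyldimethylsilyloxy)-4-methylpent-3-enyl]-8-(triisopropylsilyloxy)naphthalene-1,4-dione
Conditions: Ag2O, MgSO4, CH2Cl2, 25 °C
Reagents that add atoms: none
Why: Neutral hydroquinone-to-quinone oxidation with Ag2O can only touch ring A because both oxygens of ring B are blocked, and it removes the electron-rich diol before the benzylic C1'–O bond is exposed.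

**Step 8**
Reactants: 13 5-acetoxy-7-[(R)-1-(tert-butyldimethylsilyloxy)-4-methylpent-3-enyl]-8-(triisopropylsilyloxy)naphthalene-1,4-dione
Product: 14 5-acetoxy-8-hydroxy-7-[(R)-1-hydroxy-4-methylpent-3-enyl]naphthalene-1,4-dione
Conditions: HF·pyridine, pyridine, THF, 0 to 25 °C (plastic vessel)
Reagents that add atoms: none
Why: Fluoride-driven Si–O cleavage under pyridine-buffered conditions should remove the aryl and the secondary alkyl silyl ethers without breaking the C1'–O bond, the acetate or the trisubstituted alkene.

**Step 9**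
Reactants: 14 5-acetoxy-8-hydroxy-7-[(R)-1-hydroxy-4-methylpent-3-enyl]naphthalene-1,4-dione
Product: 15 5,8-dihydroxy-2-[(R)-1-hydroxy-4-methylpent-3-enyl]naphthalene-1,4-dione
Conditions: K2CO3 (2 equiv), MeOH, 0 °C, argon; 1 M HCl to pH 4
Reagents that add atoms: none
Why: Base-promoted methanolysis (transesterification) of a phenolic acetate that is activated by the peri quinone carbonyl frees the second phenol, and the product is drawn as its usual 2-substituted tautomer.

**Step 10**
Reactants: 16 2,3-dimethylbut-2-ene
Product: 18 3,4-dimethylpent-3-enoic acid, via 2,3-dimethylbut-2-enylpotassium 17 (not isolated)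
Conditions: n-BuLi, KOt-Bu, hexane, 25 °C; CO2 (s), THF, −78 °C; 1 M HCl
Reagents that add atoms: carbon dioxide, O=C=O
Why: Lochmann–Schlosser superbase metalation of one of twelve equivalent allylic hydrogens gives a single allylpotassium, whose carboxylation should take place at the primary terminus because attack at the other terminus would build a quaternary carbon.

**Step 11**
Reactants: 15 5,8-dihydroxy-2-[(R)-1-hydroxy-4-methylpent-3-enyl]naphthalene-1,4-dione; 18 3,4-dimethylpent-3-enoic acid
Product: 20 (R)-1-(5,8-dihydroxy-1,4-dioxo-1,4-dihydronaphthalen-2-yl)-4-methylpent-3-enyl 3,4-dimethylpent-3-enoate (target), via O-acylisourea 19 (not isolated)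
Conditions: DCC, DMAP (20 mol %), CH2Cl2, 0 to 25 °C
Reagents that add atoms: none
Why: Steglich esterification, the established way to esters of 15, should acylate only the side-chain hydroxyl because both phenols are tied up in hydrogen bonds to the quinone carbonyls, and the C1'–O bond is not broken, so (R) is retained.

**Compound list**

1 | methyl (R)-oxirane-2-carboxylate | COC(=O)[C@H]1CO1 | starting material
2 | 2-methylprop-1-enylmagnesium bromide | CC(C)=C[Mg]Br | starting material
3 | methyl (R)-2-hydroxy-5-methylhex-4-enoate | CC(C)=CC[C@@H](O)C(=O)OC | intermediate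
4 | methyl (R)-2-(tert-butyldimethylsilyloxy)-5-methylhex-4-enoate | CC(C)=CC[C@@H](O[Si](C)(C)C(C)(C)C)C(=O)OC | intermediate
5 | lithium (R)-1,1-dibromo-3-(tert-butyldimethylsilyloxy)-6-methylhepta-1,5-dien-2-olate | CC(C)=CC[C@@H](O[Si](C)(C)C(C)(C)C)C([O-])=C(Br)Br.[Li+] | intermediate
6 | lithium (R)-3-(tert-butyldimethylsilyloxy)-6-methylhept-5-en-1-yn-1-olate | CC(C)=CC[C@@H](O[Si](C)(C)C(C)(C)C)C#C[O-].[Li+] | intermediate
7 | (R)-3-(tert-butyldimethylsilyloxy)-6-methyl-1-(triisopropylsilyloxy)hept-5-en-1-yne | CC(C)=CC[C@@H](O[Si](C)(C)C(C)(C)C)C#CO[Si](C(C)C)(C(C)C)C(C)C | intermediate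
8 | 2',5'-dimethoxyacetophenone | COc1ccc(OC)c(c1)C(C)=O | starting material
9 | 1-(2,5-dimethoxyphenyl)vinyl acetate | COc1ccc(OC)c(c1)C(=C)OC(C)=O | intermediate
10 | 2-(1-acetoxyvinyl)-1,4-benzoquinone | CC(=O)OC(=C)C1=CC(=O)C=CC1=O | intermediate
11 | 4-acetoxy-2-[(R)-1-(tert-butyldimethylsilyloxy)-4-methylpent-3-enyl]-1-(triisopropylsilyloxy)-3,8a-dihydronaphthalene-5,8-dione (both C8a epimers) | CC(C)=CC[C@@H](O[Si](C)(C)C(C)(C)C)C1=C(O[Si](C(C)C)(C(C)C)C(C)C)C2C(=O)C=CC(=O)C2=C(OC(C)=O)C1 | intermediate
12 | 5,8-dihydroxy-3-[(R)-1-(tert-butyldimethylsilyloxy)-4-methylpent-3-enyl]-4-(triisopropylsilyloxy)naphthalen-1-yl acetate | CC(C)=CC[C@@H](O[Si](C)(C)C(C)(C)C)c1cc(OC(C)=O)c2c(O)ccc(O)c2c1O[Si](C(C)C)(C(C)C)C(C)C | intermediate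
13 | 5-acetoxy-7-[(R)-1-(tert-butyldimethylsilyloxy)-4-methylpent-3-enyl]-8-(triisopropylsilyloxy)naphthalene-1,4-dione | CC(C)=CC[C@@H](O[Si](C)(C)C(C)(C)C)c1cc(OC(C)=O)c2C(=O)C=CC(=O)c2c1O[Si](C(C)C)(C(C)C)C(C)C | intermediate
14 | 5-acetoxy-8-hydroxy-7-[(R)-1-hydroxy-4-methylpent-3-enyl]naphthalene-1,4-dione | CC(C)=CC[C@@H](O)c1cc(OC(C)=O)c2C(=O)C=CC(=O)c2c1O | intermediate
15 | 5,8-dihydroxy-2-[(R)-1-hydroxy-4-methylpent-3-enyl]naphthalene-1,4-dione | CC(C)=CC[C@@H](O)C1=CC(=O)c2c(O)ccc(O)c2C1=O | intermediate
16 | 2,3-dimethylbut-2-ene | CC(C)=C(C)C | starting material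
17 | 2,3-dimethylbut-2-enylpotassium | CC(C)=C(C)[CH2-].[K+] | intermediate
18 | 3,4-dimethylpent-3-enoic acid | CC(C)=C(C)CC(=O)O | intermediate
19 | O-(3,4-dimethylpent-3-enoyl)-N,N'-dicyclohexylisourea | CC(C)=C(C)CC(=O)OC(=NC1CCCCC1)NC1CCCCC1 | intermediate
20 | (R)-1-(5,8-dihydroxy-1,4-dioxo-1,4-dihydronaphthalen-2-yl)-4-methylpent-3-enyl 3,4-dimethylpent-3-enoate | CC(C)=CC[C@@H](OC(=O)CC(C)=C(C)C)C1=CC(=O)c2c(O)ccc(O)c2C1=O | target

**Step count**

Total step count: 11. Longest linear sequence: 8 steps (1, 2, 3, 6, 7, 8, 9, 11).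

**Steps most likely to fail**

**Step 6.** Three processes may go wrong.
- The cycloaddition may show poor orientational selectivity, with the nucleophilic alkyne carbon attacking the ring CH instead of the exocyclic CH2.
- The ynol ether may add to the unsubstituted C6–C7 alkene of the quinone.
- Self-dimerisation of the vinylquinone may outrun the cross reaction.

The fallback uses known chemistry, sets out from 4 and comes back to the route at 15. i-Bu2AlH (CH2Cl2, −78 °C) should reduce 4 to (R)-2-(tert-butyldimethylsilyloxy)-5-methylhex-4-enal F1. Dimethyl (1-diazo-2-oxopropyl)phosphonate (K2CO3, MeOH, Ohira–Bestmann homologation) should convert this into (R)-3-(tert-butyldimethylsilyloxy)-6-methylhept-5-en-1-yne F2. Hydroquinone and MOMCl (i-Pr2NEt) give 1,4-bis(methoxymethoxy)benzene F3. Ortho-lithiation (n-BuLi), addition to Cr(CO)6 and O-methylation (Me3OBF4) turn F3 into pentacarbonyl{[2,5-bis(methoxymethoxy)phenyl](methoxy)carbene}chromium F4.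

Dötz benzannulation of F2 and F4 (THF, 50 °C) places the larger alkyne substituent next to the new phenol. It should give 2-[(R)-1-(tert-butyldimethylsilyloxy)-4-methylpent-3-enyl]-4-methoxy-5,8-bis(methoxymethoxy)naphthalen-1-ol F5. (NH4)2Ce(NO3)6 then oxidises this to 2-[(R)-1-(tert-butyldimethylsilyloxy)-4-methylpent-3-enyl]-5,8-bis(methoxymethoxy)naphthalene-1,4-dione F6. Dilute HCl in MeOH–THF removes both acetals and the silyl ether to reach 15.

**Step 5.** The enol ester may hydrolyse in the acidic aqueous oxidant, the oxidant may attack the styrene-type double bond, or the vinylquinone may dimerise on concentration.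

The fallback changes the protecting-group plan so that the quinone is released without water. It sets out from 8 and comes back at 10. BBr3 (CH2Cl2) demethylates 8 to 2',5'-dihydroxyacetophenone F7. TBSCl and imidazole give 2',5'-bis(tert-butyldimethylsilyloxy)acetophenone F8. KN(SiMe3)2 followed by Ac2O gives 1-[2,5-bis(tert-butyldimethylsilyloxy)phenyl]vinyl acetate F9. Pyridinium chlorochromate, C5H5NH[CrO3Cl], in dry CH2Cl2 (the known release of quinones from hydroquinone bis-silyl ethers) then gives 10.

**Step 3.** The amide base may enolise the ester before addition and erode the configuration at C1', silylation may occur at carbon instead of oxygen, or the 1,2-shift may remain incomplete.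

The fallback reaches the ynolate by oxidation of an acetylide instead of by rearrangement. It sets out from 4 and comes back at 6. Reduction of 4 as above gives the aldehyde F1. CBr4 and PPh3 (Corey–Fuchs) give (R)-1,1-dibromo-3-(tert-butyldimethylsilyloxy)-6-methylhepta-1,5-diene F10. n-BuLi (2 equiv) gives lithium (R)-3-(tert-butyldimethylsilyloxy)-6-methylhept-5-en-1-yn-1-ide F11. t-BuOOLi (from t-BuOOH and LiN(SiMe3)2) oxidises the acetylide to ynolate 6, which is silylated as in step 3.

**Further compounds**

F1 | step 6 | (R)-2-(tert-butyldimethylsilyloxy)-5-methylhex-4-enal | CC(C)=CC[C@@H](O[Si](C)(C)C(C)(C)C)C=O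
F2 | step 6 | (R)-3-(tert-butyldimethylsilyloxy)-6-methylhept-5-en-1-yne | CC(C)=CC[C@@H](O[Si](C)(C)C(C)(C)C)C#C
F3 | step 6 | 1,4-bis(methoxymethoxy)benzene | COCOc1ccc(OCOC)cc1
F4 | step 6 | pentacarbonyl{[2,5-bis(methoxymethoxy)phenyl](methoxy)carbene}chromium | COCOc1ccc(OCOC)c(c1)C(OC)=[Cr].[C-]#[O+].[C-]#[O+].[C-]#[O+].[C-]#[O+].[C-]#[O+]
F5 | step 6 | 2-[(R)-1-(tert-butyldimethylsilyloxy)-4-methylpent-3-enyl]-4-methoxy-5,8-bis(methoxymethoxy)naphthalen-1-ol | CC(C)=CC[C@@H](O[Si](C)(C)C(C)(C)C)c1cc(OC)c2c(OCOC)ccc(OCOC)c2c1O
F6 | step 6 | 2-[(R)-1-(tert-butyldimethylsilyloxy)-4-methylpent-3-enyl]-5,8-bis(methoxymethoxy)naphthalene-1,4-dione | CC(C)=CC[C@@H](O[Si](C)(C)C(C)(C)C)C1=CC(=O)c2c(OCOC)ccc(OCOC)c2C1=O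
F7 | step 5 | 2',5'-dihydroxyacetophenone | CC(=O)c1cc(O)ccc1O
F8 | step 5 | 2',5'-bis(tert-butyldimethylsilyloxy)acetophenone | CC(=O)c1cc(O[Si](C)(C)C(C)(C)C)ccc1O[Si](C)(C)C(C)(C)C
F9 | step 5 | 1-[2,5-bis(tert-butyldimethylsilyloxy)phenyl]vinyl acetate | CC(=O)OC(=C)c1cc(O[Si](C)(C)C(C)(C)C)ccc1O[Si](C)(C)C(C)(C)C
F10 | step 3 | (R)-1,1-dibromo-3-(tert-butyldimethylsilyloxy)-6-methylhepta-1,5-diene | CC(C)=CC[C@@H](O[Si](C)(C)C(C)(C)C)C=C(Br)Br
F11 | step 3 | lithium (R)-3-(tert-butyldimethylsilyloxy)-6-methylhept-5-en-1-yn-1-ide | CC(C)=CC[C@@H](O[Si](C)(C)C(C)(C)C)C#[C-].[Li+]
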